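Prostanoid numbering is used (ester C1; ring C8–C12). Everything rests on cutting the C6–C7 single bond of the cross-conjugated dienone. C7 is the exocyclic β-carbon of the C9 ketone on the cyclopentenone ring, so it can be carried as the Z enol triflate of an α'-formyl ketone, whose lithium chelate places the triflate cis to C9. A stereoretentive Stille coupling with an (E)-γ-hydroxy vinylstannane (C1–C6, C4 carbinol set by CBS reduction) then joins two unprotected halves, completes the 5E,7Z dienone and gives the target directly; the vinylogous acyl triflate reacts ahead of the C10–Br bond.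

Key step: step 12

Remark: compounds 1, 2, 5, 17 and 18 are taken as commercial; the target is read from the SMILES as 4S, 5E, 7Z, 12R, 14Z, 17Z.

Step 1
Reactants: 1 (R)-4-[(tert-butyldimethylsilyl)oxy]cyclopent-2-en-1-one; 2 propargyl bromide (3-bromoprop-1-yne)
Product: 4 (1S,4R)-4-[(tert-butyldimethylsilyl)oxy]-1-(prop-2-yn-1-yl)cyclopent-2-en-1-ol, via propargylmagnesium bromide 3 (not isolated)
Conditions: 2, Mg, HgCl2 (cat.), Et2O, 0 °C; then 1, Et2O, −78 °C; aq NH4Cl
Reagents that add atoms: none
Why: Grignard 1,2-addition of the propargyl/allenyl magnesium reagent to the enone carbonyl gives the homopropargylic tertiary alcohol, and attack anti to the silyloxy group sets the carbinol centre (future C12) cis to OTBS; the minor diastereomer can be removed by chromatography before the silyloxy centre is erased.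

Step 2
Reactants: 4 (1S,4R)-4-[(tert-butyldimethylsilyl)oxy]-1-(prop-2-yn-1-yl)cyclopent-2-en-1-ol; 5 pent-2-yn-1-yl bromide
Product: 6 (1S,4R)-4-[(tert-butyldimethylsilyl)oxy]-1-(octa-2,5-diyn-1-yl)cyclopent-2-en-1-ol
Conditions: CuI (1 equiv), Bu4NI (cat.), Cs2CO3, DMF, rt
Reagents that add atoms: none
Why: Copper-mediated coupling of the terminal alkyne, through its copper acetylide, with the propargylic bromide should give the skipped 1,4-diyne under mild carbonate conditions that leave the tertiary alcohol and the silyl ether untouched.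

Step 3
Reactants: 6 (1S,4R)-4-[(tert-butyldimethylsilyl)oxy]-1-(octa-2,5-diyn-1-yl)cyclopent-2-en-1-ol
Product: 7 (1S,4R)-4-[(tert-butyldimethylsilyl)oxy]-1-[(2Z,5Z)-octa-2,5-dien-1-yl]cyclopent-2-en-1-ol
Conditions: H2 (1 atm), Pd/CaCO3 poisoned with Pb(OAc)2 (Lindlar catalyst), quinoline, EtOAc, rt, stopped after two equivalents of H2
Reagents that add atoms: none
Why: Lindlar semihydrogenation adds hydrogen syn to both alkynes and so sets the 14Z and 17Z alkenes, while the hindered ring alkene flanked by two oxygenated carbons should not be reduced on the poisoned catalyst.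

Step 4
Reactants: 7 (1S,4R)-4-[(tert-butyldimethylsilyl)oxy]-1-[(2Z,5Z)-octa-2,5-dien-1-yl]cyclopent-2-en-1-ol
Product: 8 (1S,4R)-1-[(2Z,5Z)-octa-2,5-dien-1-yl]cyclopent-2-ene-1,4-diol
Conditions: Bu4NF, THF, 0 °C to rt
Reagents that add atoms: none
Why: Fluoride-mediated desilylation frees the secondary allylic alcohol without touching any stereocentre or alkene.

Step 5
Reactants: 8 (1S,4R)-1-[(2Z,5Z)-octa-2,5-dien-1-yl]cyclopent-2-ene-1,4-diol
Product: 9 (S)-4-hydroxy-4-[(2Z,5Z)-octa-2,5-dien-1-yl]cyclopent-2-en-1-one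
Conditions: activated MnO2 (excess), CH2Cl2, rt
Reagents that add atoms: none
Why: Allylic oxidation with MnO2 converts only the secondary allylic alcohol into the enone (the tertiary alcohol cannot be oxidised), which transposes the functionality so that the carbinol carbon becomes C12 and the new ketone C9.

Step 6
Reactants: 9 (S)-4-hydroxy-4-[(2Z,5Z)-octa-2,5-dien-1-yl]cyclopent-2-en-1-one
Product: 10 (1S,4S,5R)-4-hydroxy-4-[(2Z,5Z)-octa-2,5-dien-1-yl]-6-oxabicyclo[3.1.0]hexan-2-one (epoxide cis to the hydroxyl)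
Conditions: 30% aq H2O2, NaOH (0.2 equiv), MeOH, 0 °C
Reagents that add atoms: hydrogen peroxide, OO
Why: Weitz–Scheffer epoxidation: hydroperoxide adds conjugately only to the electron-poor C10=C11 enone bond and not to the isolated Z alkenes; attack anti to the octadienyl chain is expected, but both epoxide diastereomers converge in step 7, so this configuration is of no consequence.

Step 7
Reactants: 10 (1S,4S,5R)-4-hydroxy-4-[(2Z,5Z)-octa-2,5-dien-1-yl]-6-oxabicyclo[3.1.0]hexan-2-one
Product: 12 (S)-2-bromo-4-hydroxy-4-[(2Z,5Z)-octa-2,5-dien-1-yl]cyclopent-2-en-1-one, via trans-bromohydrin 11 (not isolated)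
Conditions: 48% aq HBr (1.5 equiv), acetone, 0 °C to rt
Reagents that add atoms: hydrogen bromide, Br
Why: Acid-promoted opening of the α,β-epoxy ketone by bromide at the α-carbon C10 (SN2, remote from the quaternary C12) gives the trans-bromohydrin, which dehydrates through its enol to leave the bromine on C10 of the re-formed enone (epoxy ketone to α-halo enone conversion).

Step 8
Reactants: 12 (S)-2-bromo-4-hydroxy-4-[(2Z,5Z)-octa-2,5-dien-1-yl]cyclopent-2-en-1-one
Product: 14 (4R,5Z)-2-bromo-4-hydroxy-5-(hydroxymethylidene)-4-[(2Z,5Z)-octa-2,5-dien-1-yl]cyclopent-2-en-1-one, via dilithium alkoxide dienolate 13 (not isolated)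
Conditions: LiN(SiMe3)2 (2.2 equiv), THF, −78 °C; HCO2CH2CF3 (1.3 equiv), −78 °C; AcOH quench
Reagents that add atoms: 2,2,2-trifluoroethyl formate, O=COCC(F)(F)F
Why: Claisen-type C-formylation of the kinetic α'-enolate at C8, the only enolisable position because C12 is quaternary; the C12 alkoxide of the dianion cannot leave as oxide, which should suppress β-elimination, and the product rests as the hydrogen-bonded Z enol.

Step 9
Reactants: 14 (4R,5Z)-2-bromo-4-hydroxy-5-(hydroxymethylidene)-4-[(2Z,5Z)-octa-2,5-dien-1-yl]cyclopent-2-en-1-one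
Product: 16 (Z)-[(5R)-3-bromo-5-hydroxy-5-[(2Z,5Z)-octa-2,5-dien-1-yl]-2-oxocyclopent-3-en-1-ylidene]methyl trifluoromethanesulfonate, via lithium enolate chelate 15 (not isolated)
Conditions: LiN(SiMe3)2 (1.05 equiv), THF, −78 °C; PhNTf2, −78 to 0 °C; aq NH4Cl
Reagents that add atoms: N-phenylbis(trifluoromethanesulfonimide), O=S(=O)(N(c1ccccc1)S(=O)(=O)C(F)(F)F)C(F)(F)F
Why: O-sulfonylation of the 1,3-dicarbonyl enolate at the less hindered formyl oxygen; the lithium chelate holds the two oxygens cis, so the triflate should end up cis to C9 (Z), as in Z-selective enol triflate formation from chelated β-keto ester enolates, and one equivalent of base leaves the tertiary alcohol free.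

Step 10
Reactants: 17 methyl 4-chloro-4-oxobutanoate; 18 (E)-1,2-bis(tributylstannyl)ethene
Product: 19 methyl (E)-4-oxo-6-(tributylstannyl)hex-5-enoate
Conditions: 18 (1.3 equiv), BnPdCl(PPh3)2 (2 mol%), CHCl3, 60 °C
Reagents that add atoms: none
Why: Stille acylation of the alkenylstannane by the acid chloride proceeds with retention of the E geometry and should stop after one acylation because the resulting β-stannyl enone is a far poorer transmetalation partner than 18.

Step 11
Reactants: 19 methyl (E)-4-oxo-6-(tributylstannyl)hex-5-enoate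
Product: 20 methyl (4S,5E)-4-hydroxy-6-(tributylstannyl)hex-5-enoate
Conditions: (R)-2-methyl-CBS-oxazaborolidine (0.2 equiv), catecholborane, toluene, −78 °C; MeOH, then pH 7 buffer
Reagents that add atoms: none
Why: Corey–Bakshi–Shibata reduction: the β-stannylvinyl group acts as the large substituent, so the (R)-oxazaborolidine should deliver hydride to the face that gives the 4S allylic alcohol, and the ester is inert at −78 °C; neutral work-up avoids lactonisation.

Step 12
Reactants: 16 (Z)-[(5R)-3-bromo-5-hydroxy-5-[(2Z,5Z)-octa-2,5-dien-1-yl]-2-oxocyclopent-3-en-1-ylidene]methyl trifluoromethanesulfonate; 20 methyl (4S,5E)-4-hydroxy-6-(tributylstannyl)hex-5-enoate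
Product: 21 methyl (4S,5E,7Z,12R,14Z,17Z)-10-bromo-4,12-dihydroxy-9-oxoprosta-5,7,10,14,17-pentaen-1-oate (target)
Conditions: Pd2(dba)3 (5 mol%), AsPh3 (20 mol%), CuI (10 mol%), NMP, rt, dark
Reagents that add atoms: none
Why: Stille coupling: zerovalent palladium inserts into the C7–O bond of the vinylogous acyl triflate 16 with retention, the (E)-alkenylstannane 20 transmetalates (accelerated by CuI) with retention, and reductive elimination forms the C6–C7 bond and so releases the cross-conjugated dienone directly. The closest known reaction type is the coupling of enol triflates of 1,3-dicarbonyl compounds (β-triflyloxy enones) with alkenylstannanes. No ring is closed and no stereocentre is created; C4 and C12 arrive intact from 20 and 16, and the 5E and 7Z geometries are transferred from the stannane and the triflate. The selectivity required is reaction at C7–OTf in preference to C10–Br, which the substrate secures because the triflate sits β to the C9 carbonyl and should undergo oxidative addition at room temperature far faster than the α-bromoenone. Neutral, base-free conditions in the dark spare the two free hydroxyls, the lactonisation-prone γ-hydroxy ester and the photolabile Z dienone.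

Compound list
1 | (R)-4-[(tert-butyldimethylsilyl)oxy]cyclopent-2-en-1-one | O=C1C=C[C@H](O[Si](C)(C)C(C)(C)C)C1 | starting material
2 | propargyl bromide (3-bromoprop-1-yne) | C#CCBr | starting material
3 | propargylmagnesium bromide | C#CC[Mg]Br | intermediate (not isolated)
4 | (1S,4R)-4-[(tert-butyldimethylsilyl)oxy]-1-(prop-2-yn-1-yl)cyclopent-2-en-1-ol | C#CC[C@@]1(O)C=C[C@H](O[Si](C)(C)C(C)(C)C)C1 | intermediate
5 | pent-2-yn-1-yl bromide (1-bromopent-2-yne) | CCC#CCBr | starting material
6 | (1S,4R)-4-[(tert-butyldimethylsilyl)oxy]-1-(octa-2,5-diyn-1-yl)cyclopent-2-en-1-ol | CCC#CCC#CC[C@@]1(O)C=C[C@H](O[Si](C)(C)C(C)(C)C)C1 | intermediate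
7 | (1S,4R)-4-[(tert-butyldimethylsilyl)oxy]-1-[(2Z,5Z)-octa-2,5-dien-1-yl]cyclopent-2-en-1-ol | CC/C=C\C/C=C\C[C@@]1(O)C=C[C@H](O[Si](C)(C)C(C)(C)C)C1 | intermediate
8 | (1S,4R)-1-[(2Z,5Z)-octa-2,5-dien-1-yl]cyclopent-2-ene-1,4-diol | CC/C=C\C/C=C\C[C@@]1(O)C=C[C@H](O)C1 | intermediate
9 | (S)-4-hydroxy-4-[(2Z,5Z)-octa-2,5-dien-1-yl]cyclopent-2-en-1-one | CC/C=C\C/C=C\C[C@@]1(O)C=CC(=O)C1 | intermediate
10 | (1S,4S,5R)-4-hydroxy-4-[(2Z,5Z)-octa-2,5-dien-1-yl]-6-oxabicyclo[3.1.0]hexan-2-one (epoxide cis to OH) | CC/C=C\C/C=C\C[C@@]1(O)[C@@H]2O[C@@H]2C(=O)C1 | intermediate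
11 | (2R,3S,4S)-2-bromo-3,4-dihydroxy-4-[(2Z,5Z)-octa-2,5-dien-1-yl]cyclopentan-1-one (trans-bromohydrin) | CC/C=C\C/C=C\C[C@@]1(O)[C@H](O)[C@@H](Br)C(=O)C1 | intermediate (not isolated)
12 | (S)-2-bromo-4-hydroxy-4-[(2Z,5Z)-octa-2,5-dien-1-yl]cyclopent-2-en-1-one | CC/C=C\C/C=C\C[C@@]1(O)C=C(Br)C(=O)C1 | intermediate
13 | dilithium alkoxide dienolate of 12 | CC/C=C\C/C=C\C[C@@]1(O[Li])C=C(Br)C(O[Li])=C1 | intermediate (not isolated)
14 | (4R,5Z)-2-bromo-4-hydroxy-5-(hydroxymethylidene)-4-[(2Z,5Z)-octa-2,5-dien-1-yl]cyclopent-2-en-1-one | CC/C=C\C/C=C\C[C@@]1(O)C=C(Br)C(=O)/C1=C\O | intermediate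
15 | lithium enolate chelate of 14 | CC/C=C\C/C=C\C[C@@]1(O)C=C(Br)C(=O)/C1=C\O[Li] | intermediate (not isolated)
16 | (Z)-[(5R)-3-bromo-5-hydroxy-5-[(2Z,5Z)-octa-2,5-dien-1-yl]-2-oxocyclopent-3-en-1-ylidene]methyl trifluoromethanesulfonate | CC/C=C\C/C=C\C[C@@]1(O)C=C(Br)C(=O)/C1=C\OS(=O)(=O)C(F)(F)F | intermediate
17 | methyl 4-chloro-4-oxobutanoate | COC(=O)CCC(Cl)=O | starting material
18 | (E)-1,2-bis(tributylstannyl)ethene | CCCC[Sn](CCCC)(CCCC)/C=C/[Sn](CCCC)(CCCC)CCCC | starting material
19 | methyl (E)-4-oxo-6-(tributylstannyl)hex-5-enoate | CCCC[Sn](CCCC)(CCCC)/C=C/C(=O)CCC(=O)OC | intermediate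
20 | methyl (4S,5E)-4-hydroxy-6-(tributylstannyl)hex-5-enoate | CCCC[Sn](CCCC)(CCCC)/C=C/[C@@H](O)CCC(=O)OC | intermediate
21 | methyl (4S,5E,7Z,12R,14Z,17Z)-10-bromo-4,12-dihydroxy-9-oxoprosta-5,7,10,14,17-pentaen-1-oate | CC/C=C\C/C=C\C[C@@]1(O)C=C(Br)C(=O)/C1=C\C=C\[C@@H](O)CCC(=O)OC | target

Total step count: 12. Longest linear sequence: 10 steps (steps 1 to 9, then step 12); the side chain takes 2 steps (10 and 11).

Steps most likely to fail

Step 9. Loss of chelate control during sulfonylation would place the triflate trans to C9 and so invert the geometry that the coupling transfers. In that case the E isomer would be made on purpose from 14 (Tf2O, iPr2NEt, CH2Cl2, −78 °C, a non-chelated ammonium enolate) as (E)-[(5R)-3-bromo-5-hydroxy-5-[(2Z,5Z)-octa-2,5-dien-1-yl]-2-oxocyclopent-3-en-1-ylidene]methyl trifluoromethanesulfonate F1. F1 would be coupled with 20 under the conditions of step 12 to give the 7E isomer, methyl (4S,5E,7E,12R,14Z,17Z)-10-bromo-4,12-dihydroxy-9-oxoprosta-5,7,10,14,17-pentaen-1-oate F2. The C7=C8 bond of F2 would then be isomerised photochemically (daylight lamp, benzene, rt) to a photostationary mixture from which 21 is separated and F2 recycled. This fallback sets out from 14 and returns at 21.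

Step 12. The β-acylvinylpalladium intermediate may isomerise and erode the 7Z geometry, or oxidative addition at C10–Br may compete. The same bond would then be made by a Heck reaction that keeps palladium off the ring carbon C7. From 12, α'-methylenation with paraformaldehyde and N-methylanilinium trifluoroacetate (THF, reflux) would give (4R)-2-bromo-4-hydroxy-5-methylidene-4-[(2Z,5Z)-octa-2,5-dien-1-yl]cyclopent-2-en-1-one F3. From 20, iododestannylation (I2, CH2Cl2, 0 °C) would give methyl (4S,5E)-4-hydroxy-6-iodohex-5-enoate F4. Heck coupling of F3 with F4 (Pd(OAc)2, Bu4NCl, NaHCO3, DMF, rt) returns to 21. The vinyl iodide should outcompete C10–Br in oxidative addition. After insertion, the palladium on C8 has β-hydrogens only on C7 because C12 is quaternary, so the exocyclic alkene must re-form; syn elimination with the new vinyl group turned away from C12 should place it cis to C9.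

Step 8. The dianion may be consumed by O-formylation of the tertiary alkoxide or by retro-aldol ring opening. The alcohol would then be masked so that a monoanion is formylated. From 12, silylation (Me3SiCl, imidazole, CH2Cl2) would give (S)-2-bromo-4-[(2Z,5Z)-octa-2,5-dien-1-yl]-4-[(trimethylsilyl)oxy]cyclopent-2-en-1-one F5. Enolisation with LiN(iPr)2 (THF, −78 °C) and formylation with HCO2CH2CF3 would give (4R,5Z)-2-bromo-5-(hydroxymethylidene)-4-[(2Z,5Z)-octa-2,5-dien-1-yl]-4-[(trimethylsilyl)oxy]cyclopent-2-en-1-one F6. Mild acid (AcOH, THF, H2O, rt) would remove the silyl group and return to 14.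

Further compounds
F1 | step 9 | (E)-[(5R)-3-bromo-5-hydroxy-5-[(2Z,5Z)-octa-2,5-dien-1-yl]-2-oxocyclopent-3-en-1-ylidene]methyl trifluoromethanesulfonate | CC/C=C\C/C=C\C[C@@]1(O)C=C(Br)C(=O)/C1=C/OS(=O)(=O)C(F)(F)F
F2 | step 9 | methyl (4S,5E,7E,12R,14Z,17Z)-10-bromo-4,12-dihydroxy-9-oxoprosta-5,7,10,14,17-pentaen-1-oate | CC/C=C\C/C=C\C[C@@]1(O)C=C(Br)C(=O)/C1=C/C=C/[C@@H](O)CCC(=O)OC
F3 | step 12 | (4R)-2-bromo-4-hydroxy-5-methylidene-4-[(2Z,5Z)-octa-2,5-dien-1-yl]cyclopent-2-en-1-one | CC/C=C\C/C=C\C[C@@]1(O)C=C(Br)C(=O)C1=C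
F4 | step 12 | methyl (4S,5E)-4-hydroxy-6-iodohex-5-enoate | I/C=C/[C@@H](O)CCC(=O)OC
F5 | step 8 | (S)-2-bromo-4-[(2Z,5Z)-octa-2,5-dien-1-yl]-4-[(trimethylsilyl)oxy]cyclopent-2-en-1-one | CC/C=C\C/C=C\C[C@@]1(O[Si](C)(C)C)C=C(Br)C(=O)C1
F6 | step 8 | (4R,5Z)-2-bromo-5-(hydroxymethylidene)-4-[(2Z,5Z)-octa-2,5-dien-1-yl]-4-[(trimethylsilyl)oxy]cyclopent-2-en-1-one | CC/C=C\C/C=C\C[C@@]1(O[Si](C)(C)C)C=C(Br)C(=O)/C1=C\O
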